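The route opens ring C of the flavanone at the C4–C4a bond. Ring A carries six substituents, and C6 and C8 differ only in their relation to O1 (C6 para, C8 ortho). A 4-formyl-3,5-dimethoxyphenyl ether, whose two carbons ortho to the ether oxygen are equivalent, therefore encodes the C6 substituent at the phenol stage. One intramolecular Friedel–Crafts acylation of the (S)-3-aryloxy-3-phenylpropanoic acid, activated as its trifluoroacetic mixed anhydride, closes ring C, puts the formyl group at C6 and leaves C8–H for the final acylation. C2 is set beforehand by asymmetric hydrogenation and Mitsunobu inversion; the formyl carbon later becomes the methylene bridge.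

Key step: step 4

Remark: the ester is carried as the tert-butyl ester (tert-butyl benzoylacetate is taken as a catalogue compound), so that the acid is released by acid and not by hydroxide, which could expel the formyl-stabilised aryloxide by β-elimination.

Step 1
Reactants: 1 tert-butyl 3-oxo-3-phenylpropanoate
Product: 2 tert-butyl (R)-3-hydroxy-3-phenylpropanoate
Conditions: H2 (10 bar), RuCl2[(S)-BINAP](dmf)n (0.5 mol %), EtOH, 60 °C
Reagents that add atoms: none
Why: Ruthenium–BINAP hydrogenation of a β-keto ester (Noyori asymmetric hydrogenation) runs through the chelated keto ester, and with the (S)-ligand hydride should add to the ketone face that gives the (R)-carbinol of an aryl β-keto ester, which sets the only stereocenter of the route.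

Step 2
Reactants: 2 tert-butyl (R)-3-hydroxy-3-phenylpropanoate; 3 4-hydroxy-2,6-dimethoxybenzaldehyde
Product: 4 tert-butyl (S)-3-(4-formyl-3,5-dimethoxyphenoxy)-3-phenylpropanoate
Conditions: PPh3 (1.3 equiv), DIAD (1.3 equiv), toluene, 0 °C → rt
Reagents that add atoms: none
Why: In this Mitsunobu etherification the acidic para-formyl phenol displaces the alkoxyphosphonium group by SN2, so the (R)-carbinol should be converted into the (S)-aryl ether with inversion, which is the configuration C2 needs.

Step 3
Reactants: 4 tert-butyl (S)-3-(4-formyl-3,5-dimethoxyphenoxy)-3-phenylpropanoate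
Product: 5 (S)-3-(4-formyl-3,5-dimethoxyphenoxy)-3-phenylpropanoic acid
Conditions: TFA–CH2Cl2 (1:4), 0 °C → rt; evaporation, recrystallisation
Reagents that add atoms: none
Why: Acidolysis of the tert-butyl ester (E1 loss of 2-methylpropene) frees the acid without any base, so the aryloxide cannot be expelled by β-elimination and the stereocenter, which is not involved, should be kept.

Step 4
Reactants: 5 (S)-3-(4-formyl-3,5-dimethoxyphenoxy)-3-phenylpropanoic acid
Product: 7 (2S)-6-formyl-5,7-dimethoxyflavanone, via mixed trifluoroacetic anhydride 6 (not isolated)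
Conditions: (CF3CO)2O (3 equiv), CH2Cl2, 0 °C → rt
Reagents that add atoms: none
Why: Trifluoroacetic anhydride converts the acid into mixed anhydride 6, whose acyl carbon is attacked by the ring carbon next to the ether oxygen (also ortho to one methoxy group and para to the other), and loss of the ring proton and of trifluoroacetate completes an electrophilic aromatic substitution. This is the standard intramolecular Friedel–Crafts acylation by which 3-aryloxypropanoic acids are closed to chroman-4-ones. Ring C forms as a six-membered ring by attack of the arene on the exocyclic acyl group (6-exo-trig at the acyl carbon), which creates the C4–C4a bond. No stereocenter is created, and the C2 center from step 2 should survive because no base is present and the para-formyl group withdraws electron density from the ether oxygen, so protonation there and heterolysis of the benzylic C–O bond should be slow. Regioselectivity needs no external control, since the two carbons ortho to the ether oxygen are related by the local mirror plane of the aryl ring and either attack gives the same product, with the formyl group at C6 and C8 unsubstituted. The three oxygen donors are expected to outweigh the deactivation by the meta-formyl group.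

Step 5
Reactants: 7 (2S)-6-formyl-5,7-dimethoxyflavanone
Product: 8 (2S)-6-formyl-5,7-dihydroxyflavanone
Conditions: BCl3 (1 M in CH2Cl2, 5 equiv), CH2Cl2, −78 °C → 0 °C; then H2O
Reagents that add atoms: none
Why: Chelation-assisted Lewis acid ether cleavage, in which boron bound between a carbonyl oxygen (C4 ketone or formyl group) and the neighbouring methoxy oxygen activates each methyl group for SN2 attack by chloride, while at low temperature the C2–O1 ether and the aldehyde should remain intact.

Step 6
Reactants: 9 pentan-3-one
Product: 10 3-(trimethylsilyloxy)pent-2-ene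
Conditions: Me3SiCl, Et3N, DMF, 80 °C
Reagents that add atoms: chlorotrimethylsilane, C[Si](C)(C)Cl
Why: Silyl enol ether formation under equilibrating conditions traps the enol of the symmetric ketone as its trimethylsilyl ether, and only one constitutional isomer is possible.

Step 7
Reactants: 10 3-(trimethylsilyloxy)pent-2-ene; 11 malonyl dichloride
Product: 13 6-ethyl-4-hydroxy-5-methyl-2H-pyran-2-one, via 4-methyl-3,5-dioxoheptanoyl chloride 12 (not isolated)
Conditions: Et2O, −78 °C → rt
Reagents that add atoms: none
Why: Twofold acylation by malonyl dichloride (pyranone annulation of a silyl enol ether), in which C-acylation gives diketo acid chloride 12 and its ketone enol oxygen then attacks the remaining acid chloride to close the 4-hydroxy-2-pyranone.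

Step 8
Reactants: 8 (2S)-6-formyl-5,7-dihydroxyflavanone; 13 6-ethyl-4-hydroxy-5-methyl-2H-pyran-2-one
Product: 15 (2S)-6-[(6-ethyl-4-hydroxy-5-methyl-2-oxo-2H-pyran-3-yl)methyl]-5,7-dihydroxyflavanone, via Knoevenagel alkylidene 14 (not isolated)
Conditions: Hantzsch ester (diethyl 2,6-dimethyl-1,4-dihydropyridine-3,5-dicarboxylate, 1.1 equiv), L-proline (20 mol %), EtOH, rt
Reagents that add atoms: none
Why: This is an organocatalytic reductive alkylation of a cyclic 1,3-dicarbonyl compound, in which proline-promoted Knoevenagel condensation gives alkylidene 14 and the Hantzsch ester should reduce it by conjugate hydride transfer before a second pyranone can add, under conditions too mild to open ring C.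

Step 9
Reactants: 15 (2S)-6-[(6-ethyl-4-hydroxy-5-methyl-2-oxo-2H-pyran-3-yl)methyl]-5,7-dihydroxyflavanone; 16 3-methylbut-2-enoyl chloride
Product: 17 (2S)-6-[(6-ethyl-4-hydroxy-5-methyl-2-oxo-2H-pyran-3-yl)methyl]-5,7-dihydroxy-8-(3-methylbut-2-enoyl)flavanone (CNP0311807.1)
Conditions: AlCl3 (5 equiv), PhNO2–CH2Cl2, 0 °C → rt; then ice-cold 1 M HCl
Reagents that add atoms: none
Why: Friedel–Crafts C-acylation of an acylphloroglucinol, in which C8 is the only unsubstituted carbon of the electron-rich ring A so that regiochemistry is fixed, and the aluminium chelate between the new ketone and O7 should hold the enone away from that oxygen and so restrain oxa-Michael closure to a dimethylchromanone.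

Compound list
1 | tert-butyl 3-oxo-3-phenylpropanoate (tert-butyl benzoylacetate) | CC(C)(C)OC(=O)CC(=O)c1ccccc1 | starting material
2 | tert-butyl (R)-3-hydroxy-3-phenylpropanoate | CC(C)(C)OC(=O)C[C@@H](O)c1ccccc1 | intermediate
3 | 4-hydroxy-2,6-dimethoxybenzaldehyde | COc1cc(O)cc(OC)c1C=O | starting material
4 | tert-butyl (S)-3-(4-formyl-3,5-dimethoxyphenoxy)-3-phenylpropanoate | CC(C)(C)OC(=O)C[C@@H](c1ccccc1)Oc1cc(OC)c(C=O)c(OC)c1 | intermediate
5 | (S)-3-(4-formyl-3,5-dimethoxyphenoxy)-3-phenylpropanoic acid | OC(=O)C[C@@H](c1ccccc1)Oc1cc(OC)c(C=O)c(OC)c1 | intermediate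
6 | (S)-3-(4-formyl-3,5-dimethoxyphenoxy)-3-phenylpropanoic trifluoroacetic anhydride (not isolated) | O=C(C[C@@H](c1ccccc1)Oc1cc(OC)c(C=O)c(OC)c1)OC(=O)C(F)(F)F | intermediate
7 | (2S)-6-formyl-5,7-dimethoxyflavanone [(2S)-5,7-dimethoxy-4-oxo-2-phenylchromane-6-carbaldehyde] | O=Cc1c(OC)cc2c(c1OC)C(=O)C[C@@H](c1ccccc1)O2 | intermediate
8 | (2S)-6-formyl-5,7-dihydroxyflavanone | O=Cc1c(O)cc2c(c1O)C(=O)C[C@@H](c1ccccc1)O2 | intermediate
9 | pentan-3-one | CCC(=O)CC | starting material
10 | 3-(trimethylsilyloxy)pent-2-ene (E/Z mixture, geometry without consequence) | CC=C(CC)O[Si](C)(C)C | intermediate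
11 | malonyl dichloride | O=C(Cl)CC(=O)Cl | starting material
12 | 4-methyl-3,5-dioxoheptanoyl chloride (racemic at C4, not isolated) | CCC(=O)C(C)C(=O)CC(=O)Cl | intermediate
13 | 6-ethyl-4-hydroxy-5-methyl-2H-pyran-2-one | CCc1oc(=O)cc(O)c1C | intermediate
14 | (2S)-6-[(6-ethyl-5-methyl-2,4-dioxo-2H-pyran-3(4H)-ylidene)methyl]-5,7-dihydroxyflavanone (alkene geometry undefined, not isolated) | CCC1=C(C)C(=O)C(=Cc2c(O)cc3c(c2O)C(=O)C[C@@H](c2ccccc2)O3)C(=O)O1 | intermediate
15 | (2S)-6-[(6-ethyl-4-hydroxy-5-methyl-2-oxo-2H-pyran-3-yl)methyl]-5,7-dihydroxyflavanone | CCc1oc(=O)c(Cc2c(O)cc3c(c2O)C(=O)C[C@@H](c2ccccc2)O3)c(O)c1C | intermediate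
16 | 3-methylbut-2-enoyl chloride | CC(C)=CC(=O)Cl | starting material
17 | (2S)-6-[(6-ethyl-4-hydroxy-5-methyl-2-oxo-2H-pyran-3-yl)methyl]-5,7-dihydroxy-8-(3-methylbut-2-enoyl)-2-phenylchroman-4-one | CCc1oc(=O)c(Cc2c(O)c(C(=O)C=C(C)C)c3c(c2O)C(=O)C[C@@H](c2ccccc2)O3)c(O)c1C | target

Total step count: 9. Longest linear sequence: 7 steps (steps 1, 2, 3, 4, 5, 8, 9); steps 6 and 7 make the pyranone in a side branch.

Steps most likely to fail

Step 4 (key step). The formyl group may slow attack of the ring so much that the mixed anhydride instead loses the aryloxide by β-elimination, or the benzylic C–O bond may ionise and the C2 configuration erode before ring closure. The fallback sets out from acid 5 and masks the aldehyde as a dithioacetal, which makes the ring alkyl- and not acyl-substituted. Propane-1,3-dithiol with catalytic BF3·OEt2 in CH2Cl2 at 0 °C should give (S)-3-[4-(1,3-dithian-2-yl)-3,5-dimethoxyphenoxy]-3-phenylpropanoic acid F1. Trifluoroacetic anhydride in CH2Cl2 at 0 °C should then take it through the mixed trifluoroacetic anhydride of F1, F2 (not isolated), to (2S)-6-(1,3-dithian-2-yl)-5,7-dimethoxyflavanone F3. S-Methylation and hydrolysis (MeI, CaCO3, aqueous MeCN, 40 °C) should unmask the aldehyde, and the route is rejoined at 7.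

Step 9. After C-acylation the C7 oxygen may add to the enone (oxa-Michael closure to a 2,2-dimethylchromanone), acylation may stop at O-esters, or the Lewis acid may open ring C and erode C2. The fallback sets out from 15 and avoids Lewis acids. N-Iodosuccinimide in MeCN at 0 °C should iodinate the only free aromatic carbon and give (2S)-6-[(6-ethyl-4-hydroxy-5-methyl-2-oxo-2H-pyran-3-yl)methyl]-5,7-dihydroxy-8-iodoflavanone F6. A carbonylative Stille coupling with tributyl(2-methylprop-1-enyl)stannane under CO (1 atm) with PdCl2(PPh3)2 in DMF at 60 °C should then install the enone under neutral conditions, and the route is rejoined at 17.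

Step 8. Condensation at the formyl group may be slow, because it is chelated by two ortho hydroxyls on an electron-rich ring, and a second pyranone may add to the alkylidene before hydride transfer. The fallback sets out from 7, whose methyl ethers leave the aldehyde unchelated, and moves the deprotection behind the coupling. The same proline/Hantzsch ester coupling with 13 should proceed through (2S)-6-[(6-ethyl-5-methyl-2,4-dioxo-2H-pyran-3(4H)-ylidene)methyl]-5,7-dimethoxyflavanone F4 (not isolated) to (2S)-6-[(6-ethyl-4-hydroxy-5-methyl-2-oxo-2H-pyran-3-yl)methyl]-5,7-dimethoxyflavanone F5. BBr3 in CH2Cl2 (−78 °C → 0 °C) should then cleave both methyl ethers, and the route is rejoined at 15; this path also bypasses step 5.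

Further compounds
F1 | step 4 | (S)-3-[4-(1,3-dithian-2-yl)-3,5-dimethoxyphenoxy]-3-phenylpropanoic acid | OC(=O)C[C@@H](c1ccccc1)Oc1cc(OC)c(C2SCCCS2)c(OC)c1
F2 | step 4 | mixed trifluoroacetic anhydride of F1 (not isolated) | O=C(C[C@@H](c1ccccc1)Oc1cc(OC)c(C2SCCCS2)c(OC)c1)OC(=O)C(F)(F)F
F3 | step 4 | (2S)-6-(1,3-dithian-2-yl)-5,7-dimethoxyflavanone | COc1cc2c(c(OC)c1C1SCCCS1)C(=O)C[C@@H](c1ccccc1)O2
F4 | step 8 | (2S)-6-[(6-ethyl-5-methyl-2,4-dioxo-2H-pyran-3(4H)-ylidene)methyl]-5,7-dimethoxyflavanone (not isolated) | CCC1=C(C)C(=O)C(=Cc2c(OC)cc3c(c2OC)C(=O)C[C@@H](c2ccccc2)O3)C(=O)O1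
F5 | step 8 | (2S)-6-[(6-ethyl-4-hydroxy-5-methyl-2-oxo-2H-pyran-3-yl)methyl]-5,7-dimethoxyflavanone | CCc1oc(=O)c(Cc2c(OC)cc3c(c2OC)C(=O)C[C@@H](c2ccccc2)O3)c(O)c1C
F6 | step 9 | (2S)-6-[(6-ethyl-4-hydroxy-5-methyl-2-oxo-2H-pyran-3-yl)methyl]-5,7-dihydroxy-8-iodoflavanone | CCc1oc(=O)c(Cc2c(O)c(I)c3c(c2O)C(=O)C[C@@H](c2ccccc2)O3)c(O)c1C
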